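**Plan**

Numbering: C1 angular-methyl carbon, C4 isopropyl carbinol, C5 ring-fusion CH, C6–C10 the other seven-ring carbons (C8 bears the methyl).
Retrosynthetic cuts, in order: the two ester C–O bonds; the C6–O and C9–O bonds (through an O–O bridge back to the C6=C7–C8(Me)=C9 diene); C8–CH3; C7=C8 (metathesis); C4–isopropyl; C5–C6 (allylation); C1–CH3 (conjugate addition).
Enabling feature: in the seven-membered ring the C6–O and C9–O bonds are cis and flank the C7=C8 alkene. This is the footprint of a 1,4-endoperoxide, a 1,2-dioxine ring bridging C6 and C9, formed from that diene and singlet oxygen.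
Forward order: the cyclopentane (C1–C5) is present from the start; the C1 methyl, C5 allyl and C4 isopropyl groups are attached; olefin metathesis closes the seven-membered ring to a trans-hydroazulene; desaturation, triflation and methylation give the diene; the dioxine ring is formed and opened again before the two acylations.
Stereochemistry: C1 from ligand-controlled copper-catalysed conjugate methylation; C5 from enolate allylation anti to the long C1 chain; C4 from isopropyl addition anti to the C5 allyl and C1 methyl groups; C6 and C9 together from suprafacial oxygen addition on the face away from the axial C1 methyl and the C4 silyloxy group.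

Key step: step 11

Remark: in step 2 the antipode of the carbene ligand is taken to be the one that delivers methyl to the enone face giving the (R)-configured quaternary centre; both antipodes are accessible.

**Route**

Step 1
Reactants: 1 3-ethoxycyclopent-2-en-1-one; 2 2-(2-bromoethyl)-2-methyl-1,3-dioxolane
Product: 5 3-[2-(2-methyl-1,3-dioxolan-2-yl)ethyl]cyclopent-2-en-1-one, via Grignard reagent 3 (not isolated), via carbinol adduct 4 (not isolated)
Conditions: Mg, THF, 25–30 °C; 1, 0 °C; then 1 M aq HCl, 0 °C, short contact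
Reagents that add atoms: water, O
Why: Stork–Danheiser sequence, in which the Grignard reagent adds 1,2 to the vinylogous ester and brief cold aqueous acid collapses the adduct to the transposed 3-substituted enone while the slower-hydrolysing dioxolane should stay on; no stereocentre is formed.

Step 2
Reactants: 5; 6 trimethylaluminium
Product: 8 triethyl({(3R)-3-methyl-3-[2-(2-methyl-1,3-dioxolan-2-yl)ethyl]cyclopent-1-en-1-yl}oxy)silane, via aluminium enolate 7 (not isolated)
Conditions: Me3Al, Cu(OTf)2 (5 mol %), chiral sulfonate-bearing imidazolinium salt/Ag2O (carbene source, 2.5 mol %), THF, −78 °C; then Et3SiOTf, −78 → 0 °C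
Reagents that add atoms: trimethylaluminium, C[Al](C)C; triethylsilyl trifluoromethanesulfonate, CC[Si](CC)(CC)OS(=O)(=O)C(F)(F)F
Why: Copper-catalysed asymmetric conjugate addition of a trialkylaluminium to a β-substituted cyclopentenone under a chiral N-heterocyclic carbene ligand is an established route to β-quaternary cyclopentanones; the ligand selects the enone face and so sets C1, and O-silylation of the aluminium enolate fixes the enolate regiochemistry for step 3.

Step 3
Reactants: 8; 9 allyl iodide (3-iodoprop-1-ene)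
Product: 11 (2R,3R)-3-methyl-3-[2-(2-methyl-1,3-dioxolan-2-yl)ethyl]-2-(prop-2-en-1-yl)cyclopentan-1-one, via lithium enolate 10 (not isolated)
Conditions: MeLi, THF, 0 °C → rt; then allyl iodide, HMPA, −78 → −20 °C
Reagents that add atoms: allyl iodide, C=CCI
Why: Regiospecific lithium enolate generation from the silyl enol ether followed by SN2 enolate alkylation; the allyl group should enter C5 anti to the longer ketal-bearing chain on the neighbouring quaternary carbon (cis to the methyl), which sets the trans relationship that later becomes the ring fusion.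

Step 4
Reactants: 11; 12 isopropylmagnesium chloride
Product: 14 (1R,2R,3R)-3-methyl-3-[2-(2-methyl-1,3-dioxolan-2-yl)ethyl]-1-(propan-2-yl)-2-(prop-2-en-1-yl)cyclopentan-1-ol, via isopropylcerium dichloride 13 (not isolated)
Conditions: i-PrMgCl, CeCl3 (dried), THF, −78 → 0 °C; aq NH4Cl
Reagents that add atoms: isopropylmagnesium chloride, CC(C)[Mg]Cl
Why: Organocerium 1,2-addition suppresses enolisation of the hindered ketone, and attack on the carbonyl face opposite the cis-disposed C5 allyl and C1 methyl groups should place the C4 hydroxyl on their face (4β-OH, 4α-isopropyl).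

Step 5
Reactants: 14
Product: 15 4-[(1R,2R,3R)-3-hydroxy-1-methyl-3-(propan-2-yl)-2-(prop-2-en-1-yl)cyclopentyl]butan-2-one
Conditions: 1 M aq HCl, THF, rt
Reagents that add atoms: water, O
Why: Acid-catalysed ketal hydrolysis under dilute, cold conditions unmasks the methyl ketone without ionising the tertiary alcohol, and no stereocentre is touched.

Step 6
Reactants: 15
Product: 17 triethyl{[(1R,2R,3S)-3-methyl-1-(propan-2-yl)-2-(prop-2-en-1-yl)-3-{3-[(triethylsilyl)oxy]but-3-en-1-yl}cyclopentyl]oxy}silane, via dilithium alkoxide-enolate 16 (not isolated)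
Conditions: LDA (2.3 equiv), THF, −78 °C; Et3SiCl, HMPA, −78 → 0 °C
Reagents that add atoms: chlorotriethylsilane, CC[Si](Cl)(CC)CC
Why: Kinetic enolisation of the methyl ketone at the methyl group and O-silylation give the terminal silyl enol ether while the tertiary lithium alkoxide is silylated in the same flask, so one operation supplies both the metathesis partner and the C4 protecting group.

Step 7
Reactants: 17
Product: 18 triethyl{[(3R,3aR,8aS)-8a-methyl-3-(propan-2-yl)-6-[(triethylsilyl)oxy]-1,2,3,3a,4,7,8,8a-octahydroazulen-3-yl]oxy}silane (C7=C8 silyl enol ether, trans-fused)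
Conditions: second-generation Grubbs catalyst RuCl2(=CHPh)(PCy3)(H2IMes) (5 mol %), toluene (5 mM), 70 °C
Reagents that add atoms: none
Why: Ring-closing olefin metathesis between a terminal alkene and a 1,1-disubstituted silyl enol ether, a known route to cyclic silyl enol ethers, closes the seven-membered ring at C7=C8 with loss of ethene and carries the trans C1/C5 relationship into the ring fusion.

Step 8
Reactants: 18
Product: 19 (3R,3aR,8aR)-8a-methyl-3-(propan-2-yl)-3-[(triethylsilyl)oxy]-2,3,3a,7,8,8a-hexahydroazulen-6(1H)-one (C6=C7 enone, C8 ketone)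
Conditions: Pd(OAc)2 (1.05 equiv), MeCN, rt
Reagents that add atoms: none
Why: Saegusa–Ito oxidation, in which palladation of the regio-defined silyl enol ether at C7 and β-hydride elimination from C6 can only give the C6=C7 enone.

Step 9
Reactants: 19
Product: 21 (3R,3aR,8aR)-8a-methyl-3-(propan-2-yl)-3-[(triethylsilyl)oxy]-1,2,3,3a,8,8a-hexahydroazulen-6-yl trifluoromethanesulfonate, via lithium dienolate 20 (not isolated)
Conditions: LDA, THF, −78 °C; PhNTf2, −78 → 0 °C
Reagents that add atoms: N-phenylbis(trifluoromethanesulfonimide), O=S(=O)(N(c1ccccc1)S(=O)(=O)C(F)(F)F)C(F)(F)F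
Why: Kinetic α′-deprotonation of the cycloheptenone at the C9 methylene (the γ-hydrogen at C5 is tertiary and shielded) gives the cross-conjugated dienolate, and its O-triflation gives a 2-triflyloxy-1,3-diene with both double bonds already in their final positions.

Step 10
Reactants: 21; 22 methylmagnesium bromide
Product: 23 triethyl{[(3R,3aR,8aR)-6,8a-dimethyl-3-(propan-2-yl)-1,2,3,3a,8,8a-hexahydroazulen-3-yl]oxy}silane (trans-hydroazulene C6,C8-diene)
Conditions: MeMgBr, Fe(acac)3 (5 mol %), THF/NMP, −30 → 0 °C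
Reagents that add atoms: methylmagnesium bromide, C[Mg]Br
Why: Iron-catalysed Kumada-type cross-coupling of an alkenyl triflate with a methyl Grignard reagent replaces the triflate by the C8 methyl without moving either double bond.

Step 11
Reactants: 23; 24 dioxygen
Product: 25 triethyl{[(3R,3aS,4S,7S,8aR)-6,8a-dimethyl-3-(propan-2-yl)-1,2,3,3a,4,7,8,8a-octahydro-4,7-epidioxyazulen-3-yl]oxy}silane (6α,9α-endoperoxide)
Conditions: O2, tetraphenylporphyrin (cat.), visible light, CH2Cl2, −20 °C
Reagents that add atoms: dioxygen, O=O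
Why: Sensitiser-generated singlet oxygen adds as the 2π partner across the ring-held s-cis C6=C7–C8(Me)=C9 diene in a concerted suprafacial [4+2] cycloaddition, forming the C6–O and C9–O bonds and leaving the alkene at C7=C8. The closest known reaction type is the Diels–Alder-type photooxygenation of cyclic 1,3-dienes to 1,4-endoperoxides. No carbocycle closes; the only new ring is the six-membered 1,2-dioxine bridging C6 and C9, closed by cycloaddition with both bonds formed on one face. C6 and C9 are set together, cis to each other by suprafaciality, and their absolute sense follows from the face of attack, which is governed by C1 and C4: the axial C1 methyl and the C4 silyloxy group cover the β face, so oxygen should approach from the α face. The step needs face selectivity and [4+2] over ene hydroperoxidation; the ring-locked geometry and the methyl-enriched diene favour cycloaddition, and low temperature in a non-polar solvent should hold back the ene pathway.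

Step 12
Reactants: 25
Product: 26 (3R,3aS,4S,7S,8aR)-6,8a-dimethyl-3-(propan-2-yl)-3-[(triethylsilyl)oxy]-1,2,3,3a,4,7,8,8a-octahydroazulene-4,7-diol (6α,9α-diol)
Conditions: Zn dust, AcOH, CH2Cl2, 0 °C → rt
Reagents that add atoms: none
Why: Reductive cleavage of the O–O bond by zinc in acetic acid is the standard conversion of 1,4-endoperoxides into cis-2-ene-1,4-diols and leaves both C–O bonds, and so both new stereocentres, untouched.

Step 13
Reactants: 26; 27 acetic anhydride
Product: 28 (3R,3aS,4S,7S,8aR)-4-hydroxy-6,8a-dimethyl-3-(propan-2-yl)-3-[(triethylsilyl)oxy]-1,2,3,3a,4,7,8,8a-octahydroazulen-7-yl acetate (C9 monoacetate)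
Conditions: Ac2O (1.1 equiv), pyridine, CH2Cl2, 0 °C
Reagents that add atoms: acetic anhydride, CC(=O)OC(C)=O
Why: Sterically controlled pyridine-mediated acetylation, since the C9 hydroxyl lies between a CH2 and the alkene carbon whereas the C6 hydroxyl is flanked by the ring-fusion carbon carrying the quaternary C1 and the silylated C4, so one equivalent of anhydride in the cold should acylate C9 only.

Step 14
Reactants: 29 4-hydroxybenzoic acid
Product: 30 tert-butyldimethylsilyl 4-[(tert-butyldimethylsilyl)oxy]benzoate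
Conditions: t-BuMe2SiCl (2.3 equiv), imidazole, DMF, rt
Reagents that add atoms: tert-butyl(chloro)dimethylsilane, CC(C)(C)[Si](C)(C)Cl
Why: Imidazole-mediated silylation of both the phenol and the carboxylic acid gives a silyl ester that serves as a neutral precursor of the acid chloride.

Step 15
Reactants: 28; 30
Product: 32 (3R,3aS,4S,7S,8aR)-7-(acetyloxy)-6,8a-dimethyl-3-(propan-2-yl)-3-[(triethylsilyl)oxy]-1,2,3,3a,4,7,8,8a-octahydroazulen-4-yl 4-[(tert-butyldimethylsilyl)oxy]benzoate, via acid chloride 31 (not isolated)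
Conditions: 30, (COCl)2, DMF (cat.), CH2Cl2, 0 °C → rt, then evaporation; 28, Et3N, DMAP, CH2Cl2, 40 °C
Reagents that add atoms: none
Why: The silyl ester is converted by oxalyl chloride and catalytic DMF into the acid chloride without liberating HCl, and DMAP-catalysed acylation (nucleophilic catalysis) then esterifies the hindered allylic C6 hydroxyl with retention at C6.

Step 16
Reactants: 32
Product: 33 (3R,3aS,4S,7S,8aR)-7-(acetyloxy)-3-hydroxy-6,8a-dimethyl-3-(propan-2-yl)-1,2,3,3a,4,7,8,8a-octahydroazulen-4-yl 4-hydroxybenzoate (CNP0305796.2)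
Conditions: Bu4NF, AcOH (1:1), THF, 0 °C → rt
Reagents that add atoms: none
Why: Fluoride-mediated desilylation buffered with acetic acid cleaves the aryl silyl ether and the tertiary triethylsilyl ether while the acetate and the benzoate, which would suffer under unbuffered fluoride, stay in place.

**Compound list**

1 | 3-ethoxycyclopent-2-en-1-one | CCOC1=CC(=O)CC1 | starting material
2 | 2-(2-bromoethyl)-2-methyl-1,3-dioxolane | CC1(CCBr)OCCO1 | starting material
3 | [2-(2-methyl-1,3-dioxolan-2-yl)ethyl]magnesium bromide | CC1(CC[Mg]Br)OCCO1 | intermediate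
4 | 3-ethoxy-1-[2-(2-methyl-1,3-dioxolan-2-yl)ethyl]cyclopent-2-en-1-ol (racemic) | CCOC1=CC(O)(CCC2(C)OCCO2)CC1 | intermediate
5 | 3-[2-(2-methyl-1,3-dioxolan-2-yl)ethyl]cyclopent-2-en-1-one | O=C1C=C(CCC2(C)OCCO2)CC1 | intermediate
6 | trimethylaluminium | C[Al](C)C | starting material
7 | dimethylaluminium enolate of (3R)-3-methyl-3-[2-(2-methyl-1,3-dioxolan-2-yl)ethyl]cyclopentanone | CC1(OCCO1)CC[C@@]2(C)CCC(O[Al](C)C)=C2 | intermediate
8 | triethyl({(3R)-3-methyl-3-[2-(2-methyl-1,3-dioxolan-2-yl)ethyl]cyclopent-1-en-1-yl}oxy)silane | CC1(OCCO1)CC[C@@]2(C)CCC(O[Si](CC)(CC)CC)=C2 | intermediate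
9 | allyl iodide (3-iodoprop-1-ene) | C=CCI | starting material
10 | lithium enolate of (3R)-3-methyl-3-[2-(2-methyl-1,3-dioxolan-2-yl)ethyl]cyclopentanone (C4–O, C4=C5) | CC1(OCCO1)CC[C@@]2(C)CCC(O[Li])=C2 | intermediate
11 | (2R,3R)-3-methyl-3-[2-(2-methyl-1,3-dioxolan-2-yl)ethyl]-2-(prop-2-en-1-yl)cyclopentan-1-one | CC1(OCCO1)CC[C@@]2(C)CCC(=O)[C@@H]2CC=C | intermediate
12 | isopropylmagnesium chloride | CC(C)[Mg]Cl | starting material
13 | isopropylcerium dichloride | CC(C)[Ce](Cl)Cl | intermediate
14 | (1R,2R,3R)-3-methyl-3-[2-(2-methyl-1,3-dioxolan-2-yl)ethyl]-1-(propan-2-yl)-2-(prop-2-en-1-yl)cyclopentan-1-ol | CC1(OCCO1)CC[C@@]2(C)CC[C@@](O)(C(C)C)[C@@H]2CC=C | intermediate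
15 | 4-[(1R,2R,3R)-3-hydroxy-1-methyl-3-(propan-2-yl)-2-(prop-2-en-1-yl)cyclopentyl]butan-2-one | CC(=O)CC[C@@]1(C)CC[C@@](O)(C(C)C)[C@@H]1CC=C | intermediate
16 | dilithium alkoxide-enolate of 15 (tertiary alkoxide, terminal enolate) | C=C(O[Li])CC[C@@]1(C)CC[C@@](O[Li])(C(C)C)[C@@H]1CC=C | intermediate
17 | triethyl{[(1R,2R,3S)-3-methyl-1-(propan-2-yl)-2-(prop-2-en-1-yl)-3-{3-[(triethylsilyl)oxy]but-3-en-1-yl}cyclopentyl]oxy}silane | C=C(O[Si](CC)(CC)CC)CC[C@@]1(C)CC[C@@](O[Si](CC)(CC)CC)(C(C)C)[C@@H]1CC=C | intermediate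
18 | triethyl{[(3R,3aR,8aS)-8a-methyl-3-(propan-2-yl)-6-[(triethylsilyl)oxy]-1,2,3,3a,4,7,8,8a-octahydroazulen-3-yl]oxy}silane | C1C[C@@]2(C)CC[C@@](O[Si](CC)(CC)CC)(C(C)C)[C@@H]2CC=C1O[Si](CC)(CC)CC | intermediate
19 | (3R,3aR,8aR)-8a-methyl-3-(propan-2-yl)-3-[(triethylsilyl)oxy]-2,3,3a,7,8,8a-hexahydroazulen-6(1H)-one | O=C1CC[C@@]2(C)CC[C@@](O[Si](CC)(CC)CC)(C(C)C)[C@@H]2C=C1 | intermediate
20 | lithium cross-conjugated dienolate of 19 (C8–O, C8=C9, C6=C7) | [Li]OC1=CC[C@@]2(C)CC[C@@](O[Si](CC)(CC)CC)(C(C)C)[C@@H]2C=C1 | intermediate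
21 | (3R,3aR,8aR)-8a-methyl-3-(propan-2-yl)-3-[(triethylsilyl)oxy]-1,2,3,3a,8,8a-hexahydroazulen-6-yl trifluoromethanesulfonate | C1[C@@]2(C)CC[C@@](O[Si](CC)(CC)CC)(C(C)C)[C@@H]2C=CC(OS(=O)(=O)C(F)(F)F)=C1 | intermediate
22 | methylmagnesium bromide | C[Mg]Br | starting material
23 | triethyl{[(3R,3aR,8aR)-6,8a-dimethyl-3-(propan-2-yl)-1,2,3,3a,8,8a-hexahydroazulen-3-yl]oxy}silane | C1[C@@]2(C)CC[C@@](O[Si](CC)(CC)CC)(C(C)C)[C@@H]2C=CC(C)=C1 | intermediate
24 | dioxygen (used as sensitised singlet oxygen) | O=O | starting material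
25 | triethyl{[(3R,3aS,4S,7S,8aR)-6,8a-dimethyl-3-(propan-2-yl)-1,2,3,3a,4,7,8,8a-octahydro-4,7-epidioxyazulen-3-yl]oxy}silane | O3[C@H]1C[C@@]2(C)CC[C@@](O[Si](CC)(CC)CC)(C(C)C)[C@@H]2[C@@H](O3)C=C1C | intermediate
26 | (3R,3aS,4S,7S,8aR)-6,8a-dimethyl-3-(propan-2-yl)-3-[(triethylsilyl)oxy]-1,2,3,3a,4,7,8,8a-octahydroazulene-4,7-diol | O[C@H]1C[C@@]2(C)CC[C@@](O[Si](CC)(CC)CC)(C(C)C)[C@@H]2[C@@H](O)C=C1C | intermediate
27 | acetic anhydride | CC(=O)OC(C)=O | starting material
28 | (3R,3aS,4S,7S,8aR)-4-hydroxy-6,8a-dimethyl-3-(propan-2-yl)-3-[(triethylsilyl)oxy]-1,2,3,3a,4,7,8,8a-octahydroazulen-7-yl acetate | CC(=O)O[C@H]1C[C@@]2(C)CC[C@@](O[Si](CC)(CC)CC)(C(C)C)[C@@H]2[C@@H](O)C=C1C | intermediate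
29 | 4-hydroxybenzoic acid | OC(=O)c1ccc(O)cc1 | starting material
30 | tert-butyldimethylsilyl 4-[(tert-butyldimethylsilyl)oxy]benzoate | CC(C)(C)[Si](C)(C)OC(=O)c1ccc(O[Si](C)(C)C(C)(C)C)cc1 | intermediate
31 | 4-[(tert-butyldimethylsilyl)oxy]benzoyl chloride | ClC(=O)c1ccc(O[Si](C)(C)C(C)(C)C)cc1 | intermediate
32 | (3R,3aS,4S,7S,8aR)-7-(acetyloxy)-6,8a-dimethyl-3-(propan-2-yl)-3-[(triethylsilyl)oxy]-1,2,3,3a,4,7,8,8a-octahydroazulen-4-yl 4-[(tert-butyldimethylsilyl)oxy]benzoate | CC(=O)O[C@H]1C[C@@]2(C)CC[C@@](O[Si](CC)(CC)CC)(C(C)C)[C@@H]2[C@@H](OC(=O)c2ccc(O[Si](C)(C)C(C)(C)C)cc2)C=C1C | intermediate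
33 | (3R,3aS,4S,7S,8aR)-7-(acetyloxy)-3-hydroxy-6,8a-dimethyl-3-(propan-2-yl)-1,2,3,3a,4,7,8,8a-octahydroazulen-4-yl 4-hydroxybenzoate | CC(=O)O[C@H]1C[C@@]2(C)CC[C@@](O)(C(C)C)[C@@H]2[C@@H](OC(=O)c2ccc(O)cc2)C=C1C | target

**Step count and risks**

Total step count: 16. Longest linear sequence: 15 steps (steps 1–13, 15 and 16, from compound 1); step 14 is a one-step side branch.

Steps most likely to fail:

1. Step 11. Oxygen may add to the β face of the diene, or to both faces, if the axial C1 methyl and the C4 silyloxy group shield less than expected.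

2. Step 3. Facial discrimination between the methyl and the CH2CH2 chain on the quaternary carbon may be poor in the enolate alkylation, giving a cis/trans mixture at C5. The fallback sets out from 8 and comes back at 11; it replaces substrate control by catalyst control. MeLi followed by allyl chloroformate converts 8 into the allyl enol carbonate F1. Pd2(dba)3 with a chiral trans-1,2-diaminocyclohexane-derived bis(2-diphenylphosphinobenzamide) ligand in toluene then effects decarboxylative allylic alkylation (Tsuji–Trost type), in which the ligand chooses the enolate face under neutral conditions that do not epimerise the new centre, giving 11.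

3. Step 7. The silyl enol ether may hydrolyse or engage the ruthenium carbene unproductively, so that the ring does not close. The fallback sets out from 15 and comes back at 19; it uses an all-carbon diene metathesis and also bypasses step 8. RuHCl(CO)(PPh3)3 in toluene at 80 °C isomerises the allyl group of 15 to the (E)-propenyl ketone F2. Silylation as in step 6 gives the bis(triethylsilyl) compound F3. Dimethyl(methylidene)ammonium iodide adds to the silyl enol ether (Mannich reaction) to give the β-dimethylamino ketone F4. Methylation with MeI and elimination with NaHCO3 give the vinyl ketone F5. Ring-closing metathesis of F5 with the second-generation Grubbs catalyst joins the propenyl and enone carbons with loss of propene and gives enone 19 directly.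

Further compounds
F1 | step 3 | (3R)-3-methyl-3-[2-(2-methyl-1,3-dioxolan-2-yl)ethyl]cyclopent-1-en-1-yl prop-2-en-1-yl carbonate | CC1(OCCO1)CC[C@@]2(C)CCC(OC(=O)OCC=C)=C2
F2 | step 7 | 4-[(1R,2R,3R)-3-hydroxy-1-methyl-3-(propan-2-yl)-2-[(1E)-prop-1-en-1-yl]cyclopentyl]butan-2-one | CC(=O)CC[C@@]1(C)CC[C@@](O)(C(C)C)[C@@H]1/C=C/C
F3 | step 7 | triethyl{[(1R,2R,3S)-3-methyl-1-(propan-2-yl)-2-[(1E)-prop-1-en-1-yl]-3-{3-[(triethylsilyl)oxy]but-3-en-1-yl}cyclopentyl]oxy}silane | C=C(O[Si](CC)(CC)CC)CC[C@@]1(C)CC[C@@](O[Si](CC)(CC)CC)(C(C)C)[C@@H]1/C=C/C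
F4 | step 7 | 1-(dimethylamino)-5-[(1R,2R,3R)-1-methyl-3-(propan-2-yl)-2-[(1E)-prop-1-en-1-yl]-3-[(triethylsilyl)oxy]cyclopentyl]pentan-3-one | CN(C)CCC(=O)CC[C@@]1(C)CC[C@@](O[Si](CC)(CC)CC)(C(C)C)[C@@H]1/C=C/C
F5 | step 7 | 5-[(1R,2R,3R)-1-methyl-3-(propan-2-yl)-2-[(1E)-prop-1-en-1-yl]-3-[(triethylsilyl)oxy]cyclopentyl]pent-1-en-3-one | C=CC(=O)CC[C@@]1(C)CC[C@@](O[Si](CC)(CC)CC)(C(C)C)[C@@H]1/C=C/C
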